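The constants are those of an exercise.

**Slow drain.** Slowness of the two steps behind capture is the mark of this flask: 0.045 min⁻¹ and 0.018 min⁻¹ both stand below the 0.114 min⁻¹ at which fresh starting material takes up free catalyst.

starting material 0.026 M; free catalyst 3.6 mM

    starting material + free catalyst → catalyst intermediate A (k1 = 4.4 M⁻¹ min⁻¹)
    catalyst intermediate A → catalyst intermediate B (k2 = 0.045 min⁻¹)
    catalyst intermediate B → free catalyst + product (k3 = 0.018 min⁻¹)
    2 starting material → homo dimer (k4 = 0.40 M⁻¹ min⁻¹)

1. the form that holds most of the catalyst when 30% of the starting material are converted (catalyst intermediate A / free catalyst / catalyst intermediate B)
2. its share of the catalyst then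

**Frozen capture.** Up to the asked point the flask loses 30% of its starting material, so this reckoning freezes [starting material] at its midway value, 0.0221 M. The frozen capture constant, the rate constant of capture times that concentration, is 0.0972 min⁻¹. It makes capture pseudo-first-order.

**The clock.** At the frozen concentration, dimerisation uses 0.391 mM min⁻¹ of starting material, and the conversion asked for is 7.80 mM. If capture took the 3.6 mM charged, dimerisation would supply the rest in 10.7 min. Capture by then takes 2.33 mM, and one pass of correction puts the time near 14.0 min.

**Capture first.** With capture as the one step reckoned, free catalyst falls to 25.7% of the catalyst, and the remainder sits in catalyst intermediate A.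

**Adding the drain.** The two-step chain leaves 51.4% in catalyst intermediate A and 22.9% in catalyst intermediate B.

**Adding the return.** Catalyst intermediate B grows roughly as the square of time, so its mean is a third of its final share. The return to free catalyst is then 1.92% of the catalyst. That gives 27.6% free catalyst and 21.0% catalyst intermediate B, so this reckoning makes catalyst intermediate A the resting state at this moment.

**The forecast.** The forecast names catalyst intermediate A at 50%, just under the 51.4% reckoned here, from “rough mental time-stepping rather than an exact integration”.

**The flask.** The simulation gives catalyst intermediate A with 50.3% of the catalyst, at 0.231 h. The frozen constant 0.0972 min⁻¹ corresponds to a capture half-life of 0.119 h, reckoned for the stretch up to the asked point. At 0.0757 d, later than that point, the half-life of free catalyst by capture stands at 0.44 h, longer than the frozen value by a factor of 3.70.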